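How much of the charge stands as single ring after 12 min at west, south-east and south? The answer turns on the pool W, the fraction of the charge not yet read as single ring, open trimer or ring dimer.

| flask | substrate | temperature | remark | time |
|---|---|---|---|---|
| theta | 0.025 M | 20 °C | run made earlier |  |
| epsilon | 0.038 M | 50 °C | run made earlier |  |
| west | 0.050 M | 25 °C |  | 12 min |
| south-east | 0.050 M | 50 °C |  | 12 min |
| south | 0.050 M | 75 °C |  | 12 min |

| run | time / min | substrate / % | open trimer / % | ring dimer / % | single ring / % |
|---|---|---|---|---|---|
| theta | 0.417 | 35.8 | 0.2 | 0 | 4.0 |
| theta | 1.00 | 28.7 | 0.4 | 0 | 6.6 |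
| theta | 2.00 | 27.6 | 0 | 0.8 | 11.6 |
| theta | 3.00 | 26.7 | 0.8 | 2.1 | 15.0 |
| theta | 4.00 | 23.4 | 1.5 | 2.5 | 18.7 |
| theta | 6.00 | 21.8 | 2.4 | 2.9 | 24.9 |
| theta | 8.00 | 19.3 | 0.7 | 3.2 | 35.1 |
| epsilon | 0.167 | 21.5 | 0 | 2.5 | 18.2 |
| epsilon | 0.250 | 19.5 | 0.5 | 1.9 | 27.1 |
| epsilon | 0.417 | 15.0 | 0 | 3.8 | 39.7 |
| epsilon | 0.667 | 9.4 | 0.6 | 1.8 | 53.5 |
| epsilon | 0.833 | 9.4 | 0 | 2.9 | 60.7 |
| epsilon | 1.33 | 5.8 | 0 | 4.4 | 75.1 |
| epsilon | 2.50 | 0.9 | 0 | 4.5 | 90.6 |

(each reading ± 1 percentage point)

- a species is counted by the substrate in it: one ring dimer counts as two
- a species is counted by the substrate in it: one open trimer counts as three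
- a reading or a percentage of single ring counts all its forms, free or not
- a reading of substrate is of its free form alone

* which of these there is most of at the end, counted by the substrate in it, west (single ring / open trimer / ring dimer / substrate)
* which of these there is most of at the end, counted by the substrate in it, south-east (single ring / open trimer / ring dimer / substrate)
* which of these there is most of at the end, counted by the substrate in it, south (single ring / open trimer / ring dimer / substrate)
* how much there is at the end of the one of these that leads, in percent of the substrate charged: west
* how much there is at the end of the one of these that leads, in percent of the substrate charged: south-east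
* how much there is at the end of the one of these that leads, in percent of the substrate charged: south

In the theta run the pool stands at 61.0% at the last reading. Free substrate is a share f of it, read as 30.9% at 1.00 min and 31.6% at 8.00 min, so the share hardly moves while the pool drains.

If the loss from the pool is proportional to the pool, integration gives

W = exp(−k t).

Theta gives k = 0.0618 /min, and epsilon at 0.667 min gives 1.23 /min. This sets aside the difference in charge. A straight line of ln k against temperature between these two runs gives, for west, the pool constant k, the rate at which substrate and its unseen partner leave together, 0.102 /min.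

Two extremes bracket west:

unseen part absent, whole charge free: W = exp(−k t/f) = 2.11%
unseen part formed at once and then frozen, with neither entry nor return, free share f draining by itself: W = 1 − f + f exp(−k t/f) = 69.1%

The steady share places west between them, as a quick equilibrium feeding a pseudo-first-order drain:

W = exp(−k t) = 29.5%

Theta sends 90.0% of the converted material to single ring, so this reckoning gives 63.5% at west. At south-east W is <0.001%, and epsilon's share of 95.3% gives the yield there.

The forecast names single ring in each flask, with 60%, 93% and 95%, and calls the unseen pool “a fast reservoir in equilibrium with substrate”. At west it stands below the reckoning above.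

The flasks give single ring at 60.1%, 94.0% and 96.9%.

    open dimer → ring dimer (k = 0.0163 /s, Ea = 89.0 kJ/mol)
    substrate ⇌ dormant form (K = 2.20, k = 0.125 /s, Ea = 83.0 kJ/mol, ΔH = 8.00 kJ/mol)
    substrate → single ring (k = 0.00483 /s, Ea = 87.0 kJ/mol)
    crystals ⇌ single ring, rate k4*(cs4 - [single ring]) while solid is left; crystals form when [single ring] > cs4 (solubility = 24.0 mM, k = 0.0641 /s)
    substrate + open dimer → open trimer (k = 0.219 /M/s, Ea = 56.0 kJ/mol)
    2 substrate → open dimer (k = 0.0414 /M/s, Ea = 66.0 kJ/mol)
    (constants at 25 °C)

The unseen part is the dormant form, and its return to substrate is part of the reason for the west yield: without that return, single ring at west is 3.66% against 60.1%. The difference in temperature is the main reason for the gap between south and west, with single ring at 96.9% against 60.1%. West holds substrate, dormant form and open dimer summing to 28.6%, beside the reckoned 29.5%. A neighbouring flask repeats west at 10 °C, where the same line gives W = 76.1%. That flask holds 25.3% substrate, 48.5% dormant form and 2.29% open dimer, together 76.1%.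

(The earlier runs and the new flask were generated by integration for substances that don't exist, and the scatter is random.)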